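The constants and the charges of this flask stood as follows, with the question under them.

    partner + free catalyst + left-handed substrate → free catalyst + left-handed product (k1 = 120 M⁻² min⁻¹)
    partner + free catalyst + right-handed substrate → free catalyst + right-handed product (k2 = 71 M⁻² min⁻¹)
    free catalyst + impurity → spent catalyst (k3 = 30000 M⁻¹ min⁻¹)
    partner → decomposed reagent (k4 = 0.020 min⁻¹)

left-handed substrate 0.25 M; partner 3.00 equiv; free catalyst 0.17 mol%; impurity 0.32 mM; right-handed substrate 0.25 M

- free catalyst is single-handed; left-handed substrate and right-handed substrate are mirror images of each other, charged as a racemate, each of them at the stated concentration
- charge of left-handed substrate (flask): 0.25 M

* apparent order in partner when 20% of the left-handed substrate and right-handed substrate together are converted (percent change of the rate of making left-handed product for one percent more partner charged)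

The bench rule I reached for first says that a reagent charged in excess follows its charge, so that at a given conversion the rate goes with the partner charged and the order is near one. Applied honestly, with partner B at 0.750 M and the coupling taking 0.100 M of it by the chosen conversion, the rule gives 1.15. The border lies in a ratio of rates. The impurity strips the free catalyst at 9.60 min⁻¹, far faster than partner decomposes, which leaves free catalyst C at 0.105 mM. With so little catalyst, decomposition outruns coupling by 3.99 with the substrates as charged, so the rule stops working here.

I therefore counted progress in τ, the time integral of B times C, because both substrates fall exponentially in τ. Taking the mean of the constants, the chosen conversion needs τ of 0.00234 M^2 min. With C held constant, the partner decomposed on the way is the decomposition constant times τ, divided by C, or 0.445 M. This toll stays the same for any charge, since more partner merely shortens the clock. That leaves 0.205 M, so each extra percent of charge lands on a small remainder. The result is 3.66, and this leverage λ, the charge of partner over the partner left at the chosen conversion, is the apparent order.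

The forecast, slightly lower, gave 3.6, between 3.2 and 4, on this ground: “I compare runs at the same conversion”.

The simulation gave 3.6, with the conversion reached after 0.876 h. The order stood that high because the loss of partner to decomposed reagent and the loss of free catalyst to spent catalyst acted together, the first being the toll that shrinks the remainder in λ and the second the thinning of C that swells that toll. In the simulated run with the decomposition taken away, the toll drops out, so λ falls from my 3.66 to 1.15, and that run read 1.2, while the simulated run with the poisoning taken away read 1.4.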